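Start from 0.0800 M, the nucleophile charged minus the electrophile charged, in the flasks below.

    target → over-reaction product (k1 = 0.17 h⁻¹)
    electrophile + nucleophile → acid set free + target (k2 = 0.60 M⁻¹ h⁻¹)
    nucleophile + acid set free ⇌ protonated nucleophile, settled at all times (K3 = 24 M⁻¹)
    acid set free + free base ⇌ salt of the base (K4 = 360 M⁻¹, k4 = 3.2 M⁻¹ h⁻¹)

| flask | electrophile | nucleophile | free base | time |
|---|---|---|---|---|
| violet | 0.80 M | 0.880 M | 1.20 M | 15 h |
| blue | 0.80 M | 0.880 M | 1.60 M | 15 h |
| ochre | 0.80 M | 0.880 M | 2.00 M | 15 h |

- part of the electrophile that has reacted at the end, violet
- part of the electrophile that has reacted at the end, blue
- part of the electrophile that has reacted at the end, ochre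
- what raising the concentration of free base from its lowest to its highest value here does to the part of the electrophile that has reacted (changes below 5 percentage points count as none) (no change / it rises / it falls)

Count first what can touch the electrophile. The loss of target to over-reaction product makes no difference to the part reacted in violet or ochre, so strike that step. Acid set free can hold nucleophile back, but in violet at the start free base offers 430 against 21 for nucleophile, far the stronger hold at balance, and what can bind acid comes to 2.60 times the electrophile charged. So treat nucleophile as free for coupling. Step 4 runs at a finite rate while step 3 stands at balance, so some nucleophile is held meanwhile and this reckoning runs high.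

Now solve both ends. Early on the partners are nearly alike, and the electrophile falls along a hyperbola. Late, nucleophile stands near the excess, and the electrophile dies away exponentially in the excess time, one over the coupling constant times the excess, 20.8 h. Join them with the exact integral: with E = exp(−time/excess time), the part reacted is nucleophile charge times (one minus E), over nucleophile charge minus electrophile charge times E. Two times then count, the 15 h of the run and the excess time, with ratio 0.721. That gives 92.1 %. Commit to this one figure for each flask, as an estimate on the high side; free base does not stand in the formula.

The forecast says 87.5 % for violet, 89.5 % for blue and 90.5 % for ochre, with no change, “just below that ceiling and the spread under 5 points”; even its ochre lies under my figure.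

The simulation gives 87.9 %, 89.1 % and 89.8 %, a rise of 1.9 percentage points, so no change. Ochre stands 2.3 points under what 20.8 h against 15 h gave. For the forecast to miss, change the charge: ochre's answer moves by 5 points at 0.787 M of nucleophile. Carry the time to one more flask, like blue but with 2.0 M of electrophile. The excess turns into a deficit, nucleophile becomes the limiting reagent, and the deficit time, one over the coupling constant times the deficit, 1.49 h, is short against the run, so expect 44.0 %. That flask reads 44.0 %, with 0.032 % of its nucleophile left.

(The numbers belong to no real substance; what happens was integrated by code.)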